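Remark: the dienone half is treated as the 6-hydroxy-8-oxo tautomer of the SMILES, in free equilibrium with its 8-hydroxy-6-oxo form; atoms carry isochroman locants (C1, O2, C3 to C8a), the bridge carbon is C9, and the aromatic half is primed.

## Structural features

The target consists of two 3,4,5-trimethylisochroman-type bicycles, each a carbocycle (ring A, ring A′) fused to a pyran (ring B, ring B′), and the only link between them is the methylene C9 joining C7 to C7′. The primed half is a hexasubstituted resorcinol (hydroxyls on C6′ and C8′) with a saturated C1′H2–O2′ ether. The unprimed half is the same skeleton two hydrogens poorer, a 6-hydroxy-8-oxo quinone methide whose enol ether C1=C8a is conjugated to the C8 carbonyl. Each half carries the vicinal pair C3 (R, oxygen-bearing) and C4 (S, attached to C4a) with trans methyl groups, so there are four stereocentres in two identical, mutually remote pairs. The quinone methide is electrophilic at C1 toward water, amines and electron-rich arenes, the resorcinol and the doubly benzylic C9 are easily oxidised, and under acid a hydroxyl on C6′ or C8′ can condense with the neighbouring dienone carbonyl to a xanthene. The real difficulty is twofold: ring A is fully substituted, with C4a (bearing the chiral C3–C4 chain) meta to both O6 and O8, where electrophilic substitution of a resorcinol does not go, and the two halves differ only in the oxidation level of C1 yet must be told apart. The key step uses the fact that the 1,3-dioxygenated ring A is a dehydrogenated cyclohexane-1,3-dione: C4a becomes the β-carbon of an enone that also supplies C8a, C8 and C7, while C5 and C6 come from a methylmalonic ester, so the ring is assembled from four enone carbons and two malonate carbons around a side chain that already holds C3 and C4.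

## Logic of the disconnections

18 is cut at C7–C9. This bond separates the two oxidation levels: on one side 15, already a quinone methide, on the other 16, an arene carrying C9 as an aminomethyl group. A C25 problem becomes two C12 bicycles of one skeleton, and no late oxidation of one of two like halves is needed. The forward step must unmask the electrophile 17 from 16 without acid, and 15 must react through C7 as a carbon nucleophile faster than it attacks itself at C1.

16 is cut at C9–C7′ and C9–N, a Mannich retron. C7′ is the only unsubstituted ring position of 14 and lies ortho to both hydroxyls, so regiochemistry is not in question; C9 arrives with a leaving group that stays silent until heated. The forward step must stop before a second molecule of 14 is alkylated.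

15 is traced to 14 by adding hydride at C1 and a proton at oxygen; no skeletal bond is cut. Both halves thus descend from the one monomer 14. The forward oxidation must take the C1–H and not the C5 methyl hydrogens and stop after two electrons; it is run on the monomer, where there is only one C1.

14 is cut at C1–C8a, with C1 kept on O2 as the acetal carbon of 13. C8a is para to O6 and ortho to O8, so this is the one ring bond that electrophilic substitution makes readily, and the tether makes it intramolecular. Ring B disappears and a monocyclic arene remains. The forward step must close the ring faster than any intermolecular attack at C7.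

13 is de-aromatised to 12 by adding two hydrogens to ring A. The meta relation of C4a to O6 and O8, awkward in an arene, is the natural 1,3,5 relation of a 5-substituted cyclohexane-1,3-dione, so arene chemistry becomes carbonyl chemistry. The forward dehydrogenation must spare the acetal and the configuration at C4.

12 receives an ester on C5 to give 10, the retron for a decarboxylation. The ester is what lets C5 act as a stabilised carbanion while already carrying its methyl group. The forward hydrolysis and loss of CO2 must avoid acid strong enough to cleave the acetal.

10 is cut at C6–C7 (Claisen retron) to give 9, and 9 at C4a–C5 (Michael retron) to give 7 and 8. Both bonds follow natural polarity: C5 of 8 is the donor and C4a of 7 the acceptor, then C7 is the donor and an ester carbon the acceptor. A hexasubstituted ring reduces to an acyclic enone holding all the stereochemistry plus a commercial diester. The forward step must add 1,4 before 7 loses its γ-hydrogen at C4.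

7 is cut at its C=C bond (C4a=C8a in target numbering), a Wittig retron, giving 5 and 6. 6 delivers C8a, C8 and C7 in one piece. The olefination must be mild enough for an α-branched, β-oxygenated aldehyde.

5 is related to 4 by the oxidation level of the future C4a, and 4 to 3 by the group on oxygen. That group must be inert to ethoxide and hydroxide, a poor leaving group from a dienolate, and in place until the arene exists, because a free C3 hydroxyl would condense with the 1,3-dione of 12 to a bicyclic enol ether. A methoxymethyl acetal meets these demands, and its CH2 becomes C1, so no separate deprotection and no external C1 reagent are needed.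

3 is cut at the C4–CH3 bond. C3 is bought with 1, and C4 is created beside it by alkylation of 2. The forward step must give high anti selectivity.

## Other disconnections considered

Alternative 1: The cut removes C9 with both its ring bonds, C7–C9 and C9–C7′, so 18 falls into two molecules of 14 and one of formaldehyde.
- Forward key step: 14 is hydroxymethylated at C7, the benzylic alcohol dehydrates to an ortho-quinone methide, and a second molecule of 14 adds through C7′ to give the symmetrical A1. One of its two C1H2 groups must then be oxidised.
- In favour: one monomer serves both halves, no activating group is needed, and 14 has a single free ring position, so the bridging is regiochemically clean.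
- Against: A1 has two identical halves, so the closing oxidation cannot distinguish them and would be expected to leave unchanged, singly and doubly oxidised material together. The C9 methylene, flanked by two rings and four hydroxyls, is a further site for hydride abstraction. The plan also says nothing about how ring A is made.
- Comparison: on structure it is an end-game that needs a supply of 14, so it partners the chosen ring construction and does not compete with it. On mechanism the C–C bond formation (capture of a quinone methide by an enol or phenol carbon) is the equal of the chosen coupling. On step economy it is the better plan, reaching the bridged skeleton one operation sooner. The chosen plan spends that extra step to oxidise before coupling and so removes the symmetry problem; the A1 route is kept as the fallback for the last step.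

Alternative 2: The cut is at the two C4–CH3 bonds, with the C7–C9–C7′ bridge and both arenes already in place.
- Forward key step: Me2CuLi opens the two trans-(2R,3R) epoxides of A3 at their benzylic carbons with inversion to give the bis-carbinol A2. A3 would come from asymmetric epoxidation of the bis-(E)-propenyl compound A4.
- In favour: both C4 centres are set in one stereospecific, two-directional operation; absolute configuration comes from a catalyst; no ring is dehydrogenated. The bridge can be installed at the outset by joining two arenes metalated between their methoxy groups, the most reliable site for directed metalation.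
- Against: C4a is still meta to both oxygens, so the 1,3,5 pattern must be bought and the C5 methyl placed ortho to the side chain. That ortho methyl shields the benzylic epoxide carbon, so attack at the methyl-bearing carbon or rearrangement to a ketone could compete. Any error in one arm gives a diastereomer of the dimer, not a minor enantiomer. Four methyl ethers must later be cleaved with a strong Lewis acid beside benzylic C–O bonds, and the single oxidation at C1 remains as in alternative 1.
- Comparison: on structure the alternative attaches the chain to a finished arene, where the chosen plan grows the arene around the chain. On mechanism the two are equal in principle for relative configuration (stereospecific opening against 1,2-induction), and the alternative is better at fixing the position of C9. On step economy it is about equal up to the carbon skeleton and longer once deprotection and two pyran closures are counted.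

Alternative 3: The cut is the C1–O2 bond, with C1 present beforehand as an aryl methyl group.
- Forward key step: two-electron anodic oxidation (or DDQ) of the carbinol A6 turns one of the two methyls flanking the side chain into a benzylic cation, which the C3 hydroxyl captures to give A5.
- In favour: the two flanking methyls are interchangeable, so there is no regiochemical question, and ring B closes by C–H functionalisation without a C1 reagent.
- Against: the new C1–H of A5 (benzylic and α to oxygen) is easier to oxidise than the methyl it came from, so over-oxidation to a lactol or lactone is to be expected unless conversion is held back; the surviving C5 methyl is activated likewise. The phenols must be masked as methyl ethers, which means four deprotections in the dimer. The side chain with its C4 centre must be joined to an aryl carbon flanked by two ortho substituents and meta to both oxygens, the hardest position on the ring.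
- Comparison: on structure the alternative solves ring B but not ring A. On mechanism an oxidative cation can overrun, whereas the acetal-derived oxocarbenium ion of the chosen plan cannot. On redox economy of the ring-B closure the alternative is the equal of the chosen plan (which takes C1 from the protecting group) and better than an acetal closure with an external reagent. On step economy the closure itself is equal at one step, but the overall route is longer.

Key step: step 5

## Steps

Step 1
Reactants: 1 methyl (R)-3-hydroxybutanoate
Product: 3 methyl (2R,3R)-3-hydroxy-2-methylbutanoate, via dilithium dianion 2 (not isolated)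
Conditions: LiN(i-Pr)2 (2.2 equiv), THF, −78 → −20 °C; MeI, DMPU, −78 → 0 °C; cold 1 M HCl
Reagents that add atoms: iodomethane, CI
Why: Fráter–Seebach alkylation: the chelated alkoxide–enolate 2 should be methylated on the face away from the C3 methyl group, setting the new centre (the future C4) anti to the carbinol by 1,2-induction as the (2R,3R) isomer; the carbinol centre comes unchanged from the chiral pool.

Step 2
Reactants: 3 methyl (2R,3R)-3-hydroxy-2-methylbutanoate
Product: 4 methyl (2R,3R)-3-(methoxymethoxy)-2-methylbutanoate
Conditions: MeOCH2Cl, i-Pr2NEt, CH2Cl2, 0 °C → rt
Reagents that add atoms: chloromethyl methyl ether, COCCl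
Why: Standard O-alkylation of a secondary alcohol with an α-chloro ether under a hindered amine base, which does not enolise the ester, so the α-centre should be safe; the acetal CH2 introduced here is the future C1.

Step 3
Reactants: 4 methyl (2R,3R)-3-(methoxymethoxy)-2-methylbutanoate
Product: 5 (2R,3R)-3-(methoxymethoxy)-2-methylbutanal
Conditions: i-Bu2AlH (1.1 equiv), CH2Cl2, −78 °C; MeOH, then aq. potassium sodium tartrate
Reagents that add atoms: none
Why: Partial reduction of an ester with i-Bu2AlH at −78 °C stops at the aldehyde oxidation level; the aldehyde is used cold and crude so that its α-centre does not epimerise.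

Step 4
Reactants: 5 (2R,3R)-3-(methoxymethoxy)-2-methylbutanal; 6 1-(triphenylphosphoranylidene)propan-2-one
Product: 7 (3E,5S,6R)-6-(methoxymethoxy)-5-methylhept-3-en-2-one
Conditions: CH2Cl2, rt → 40 °C
Reagents that add atoms: none
Why: Wittig olefination with a stabilised acyl ylide should give the (E)-enone, and the weakly basic ylide should leave the α-centre intact; the descriptor at that carbon changes from R to S only because the CIP ranking of its neighbours changes.

Step 5
Reactants: 7 (3E,5S,6R)-6-(methoxymethoxy)-5-methylhept-3-en-2-one; 8 diethyl methylmalonate
Product: 10 ethyl 6-[(2S,3R)-3-(methoxymethoxy)butan-2-yl]-1-methyl-2,4-dioxocyclohexane-1-carboxylate (ring diastereomers), via Michael adduct 9 (not isolated)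
Conditions: 8 (2 equiv), NaOEt (1.1 equiv), EtOH, 0 °C → rt, then reflux; 1 M HCl to pH 4
Reagents that add atoms: none
Why: The sodium enolate of 8 adds 1,4 to the (E)-enone at its β-carbon (the future C4a), giving 9 with the new C4a–C5 bond and a quaternary C5; the methyl-ketone enolate of 9 then attacks one ester carbonyl and expels ethoxide, forming C6–C7, and the product is drained into its stabilised 1,3-dione enolate, which pulls the reversible sequence forward. The closest known reaction type is the Michael–Claisen (Dieckmann-type) synthesis of dihydroresorcinols from enones and malonic esters, as in the preparation of dimedone. The single ring closes by a 6-exo-trig acylation, the enolate carbon attacking an ester C=O whose oxygen stays outside the ring. The two new ring centres (C1 and C6 of the cyclohexane) form without control as a mixture, which is accepted because both become sp2 on aromatisation; the side-chain centres are not touched. The step needs 1,4- over 1,2-addition, which the soft, stabilised carbanion secures. It needs conjugate addition ahead of γ-deprotonation (which would epimerise C4 or expel the C3 oxygen by vinylogous elimination), which is secured by buffering ethoxide with excess 8 at 0 °C to rt before heating and by the poor leaving-group ability of the acetal oxygen. It needs the right Claisen regiochemistry, which is fixed because only the terminal methyl-ketone enolate reaches an ester through a six-membered transition state, the internal enolate being able to close only a four-membered ring.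

Step 6
Reactants: 10 ethyl 6-[(2S,3R)-3-(methoxymethoxy)butan-2-yl]-1-methyl-2,4-dioxocyclohexane-1-carboxylate
Product: 12 5-[(2S,3R)-3-(methoxymethoxy)butan-2-yl]-4-methylcyclohexane-1,3-dione (ring diastereomers), via keto acid 11 (not isolated)
Conditions: KOH, EtOH–H2O, reflux; then 1 M HCl to pH 3, 50 °C
Reagents that add atoms: none
Why: Saponification of the hindered ester is possible because the ring is held as its dione enolate, which resists retro-Claisen cleavage, and the β-keto acid 11 loses CO2 on gentle acidification; pH 3 and 50 °C are chosen so that the acetal should survive.

Step 7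
Reactants: 12 5-[(2S,3R)-3-(methoxymethoxy)butan-2-yl]-4-methylcyclohexane-1,3-dione
Product: 13 5-[(2S,3R)-3-(methoxymethoxy)butan-2-yl]-4-methylbenzene-1,3-diol
Conditions: 10% Pd/C, mesitylene, reflux, N2 stream
Reagents that add atoms: none
Why: Catalytic dehydrogenation of a dihydroresorcinol to a resorcinol over Pd/C: loss of one molecule of H2 from the ring followed by enolisation gives the arene, with aromatic stabilisation as driving force; the neutral medium spares the acetal, and the ring centres of 12 vanish.

Step 8
Reactants: 13 5-[(2S,3R)-3-(methoxymethoxy)butan-2-yl]-4-methylbenzene-1,3-diol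
Product: 14 (3R,4S)-3,4,5-trimethyl-3,4-dihydro-1H-isochromene-6,8-diol
Conditions: BF3·OEt2 (0.2 equiv), CH2Cl2 (0.02 M), −20 → 0 °C
Reagents that add atoms: none
Why: Oxa-Pictet–Spengler cyclisation: the Lewis acid ionises the acetal with loss of methanol, and the tethered oxocarbenium carbon is attacked by C8a (para to O6, ortho to O8) in a 6-endo closure of ring B. No stereocentre is formed, C3 and C4 are untouched, and high dilution should favour this internal position over intermolecular attack at C7.

Step 9
Reactants: 14 (3R,4S)-3,4,5-trimethyl-3,4-dihydro-1H-isochromene-6,8-diol
Product: 15 (3R,4S)-6-hydroxy-3,4,5-trimethyl-3,4-dihydro-8H-isochromen-8-one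
Conditions: DDQ (1.0 equiv; 14 added slowly), CH2Cl2, 0 °C
Reagents that add atoms: none
Why: DDQ should abstract hydride from C1, the most hydridic C–H (benzylic, α to O2, para to the C6 hydroxyl), and loss of a phenolic proton then gives the quinone methide; this is the hydride-abstraction chemistry by which DDQ oxidises isochromans and para-hydroxybenzyl ethers. Slow addition of 14 to the oxidant keeps unreacted 14 from meeting 15.

Step 10
Reactants: 14 (3R,4S)-3,4,5-trimethyl-3,4-dihydro-1H-isochromene-6,8-diol
Product: 16 (3R,4S)-7-[(dimethylamino)methyl]-3,4,5-trimethyl-3,4-dihydro-1H-isochromene-6,8-diol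
Conditions: 37% aq. CH2O (1.0 equiv) premixed with 40% aq. Me2NH (2 equiv), EtOH, 0 °C → rt
Reagents that add atoms: formaldehyde, C=O; dimethylamine, CNC
Why: Phenolic Mannich reaction: C7, ortho to both hydroxyls, is the only unsubstituted ring position, so aminomethylation can occur only there. Pre-forming the amine–formaldehyde adduct with excess amine keeps free formaldehyde away and should prevent diarylmethane formation.

Step 11
Reactants: 16 (3R,4S)-7-[(dimethylamino)methyl]-3,4,5-trimethyl-3,4-dihydro-1H-isochromene-6,8-diol; 15 (3R,4S)-6-hydroxy-3,4,5-trimethyl-3,4-dihydro-8H-isochromen-8-one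
Product: 18 (3R,4S)-7-{[(3R,4S)-6,8-dihydroxy-3,4,5-trimethyl-3,4-dihydro-1H-isochromen-7-yl]methyl}-6-hydroxy-3,4,5-trimethyl-3,4-dihydro-8H-isochromen-8-one, via ortho-quinone methide 17 (not isolated)
Conditions: 16 (1.0 equiv), 15 (1.1 equiv), toluene, 60 °C, N2 stream
Reagents that add atoms: none
Why: Thermal loss of Me2NH from 16 gives 17, to which the enol carbon C7 of the vinylogous acid 15 adds in a Michael reaction, the known trapping of Mannich-base-derived ortho-quinone methides by cyclic 1,3-dicarbonyl enols. Re-aromatisation of the acceptor ring and re-enolisation of the donor ring should give 18 directly in the right oxidation pattern; no stereocentre is formed, and the amine is swept out so that it does not remain on C1.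

## Compound list

1 | methyl (R)-3-hydroxybutanoate | C[C@@H](O)CC(=O)OC | starting material
2 | dilithium (E,3R)-1-methoxybut-1-ene-1,3-diolate (enolate oxygen cis to C3) | C[C@@H]([O-])/C=C(\[O-])OC.[Li+].[Li+] | intermediate (not isolated)
3 | methyl (2R,3R)-3-hydroxy-2-methylbutanoate | C[C@@H](O)[C@@H](C)C(=O)OC | intermediate
4 | methyl (2R,3R)-3-(methoxymethoxy)-2-methylbutanoate | COCO[C@H](C)[C@@H](C)C(=O)OC | intermediate
5 | (2R,3R)-3-(methoxymethoxy)-2-methylbutanal | COCO[C@H](C)[C@@H](C)C=O | intermediate
6 | 1-(triphenylphosphoranylidene)propan-2-one | CC(=O)C=P(c1ccccc1)(c1ccccc1)c1ccccc1 | starting material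
7 | (3E,5S,6R)-6-(methoxymethoxy)-5-methylhept-3-en-2-one | COCO[C@H](C)[C@@H](C)/C=C/C(C)=O | intermediate
8 | diethyl methylmalonate | CCOC(=O)C(C)C(=O)OCC | starting material
9 | diethyl 2-[(5S,6R)-6-(methoxymethoxy)-5-methyl-2-oxoheptan-4-yl]-2-methylpropanedioate (C4 epimers) | CCOC(=O)C(C)(C(=O)OCC)C(CC(C)=O)[C@H](C)[C@@H](C)OCOC | intermediate (not isolated)
10 | ethyl 6-[(2S,3R)-3-(methoxymethoxy)butan-2-yl]-1-methyl-2,4-dioxocyclohexane-1-carboxylate (ring centres as a mixture) | CCOC(=O)C1(C)C(=O)CC(=O)CC1[C@H](C)[C@@H](C)OCOC | intermediate
11 | 6-[(2S,3R)-3-(methoxymethoxy)butan-2-yl]-1-methyl-2,4-dioxocyclohexane-1-carboxylic acid (ring centres as a mixture) | OC(=O)C1(C)C(=O)CC(=O)CC1[C@H](C)[C@@H](C)OCOC | intermediate (not isolated)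
12 | 5-[(2S,3R)-3-(methoxymethoxy)butan-2-yl]-4-methylcyclohexane-1,3-dione (ring centres as a mixture) | CC1C(=O)CC(=O)CC1[C@H](C)[C@@H](C)OCOC | intermediate
13 | 5-[(2S,3R)-3-(methoxymethoxy)butan-2-yl]-4-methylbenzene-1,3-diol | Cc1c(O)cc(O)cc1[C@H](C)[C@@H](C)OCOC | intermediate
14 | (3R,4S)-3,4,5-trimethyl-3,4-dihydro-1H-isochromene-6,8-diol | Cc1c(O)cc(O)c2c1[C@H](C)[C@@H](C)OC2 | intermediate
15 | (3R,4S)-6-hydroxy-3,4,5-trimethyl-3,4-dihydro-8H-isochromen-8-one | CC1=C2C(=CO[C@H](C)[C@H]2C)C(=O)C=C1O | intermediate
16 | (3R,4S)-7-[(dimethylamino)methyl]-3,4,5-trimethyl-3,4-dihydro-1H-isochromene-6,8-diol | CN(C)Cc1c(O)c(C)c2c(c1O)CO[C@H](C)[C@H]2C | intermediate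
17 | (3R,4S)-8-hydroxy-3,4,5-trimethyl-7-methylidene-3,4-dihydro-1H-isochromen-6(7H)-one | C=C1C(=O)C(C)=C2C(=C1O)CO[C@H](C)[C@H]2C | intermediate (not isolated)
18 | (3R,4S)-7-{[(3R,4S)-6,8-dihydroxy-3,4,5-trimethyl-3,4-dihydro-1H-isochromen-7-yl]methyl}-6-hydroxy-3,4,5-trimethyl-3,4-dihydro-8H-isochromen-8-one | CC1=C2C(=CO[C@H](C)[C@H]2C)C(=O)C(Cc2c(O)c(C)c3c(c2O)CO[C@H](C)[C@H]3C)=C1O | target

## Step count and least certain steps

Total step count: 11. Longest linear sequence: 10 steps (steps 1 to 8, then step 9 or step 10, then step 11); steps 9 and 10 are parallel branches from 14.

Step 5 (key step). The most likely failure is deprotonation of 7 at its γ-carbon ahead of conjugate addition. The acceptor carbon is flanked by a branched centre and the donor is a tertiary carbanion, so the addition is slow and reversible, and ethoxide is released once the non-acidic adduct 9 has formed. The result would be loss of configuration at C4 or vinylogous elimination of the C3 oxygen. The fallback sets out from 8 and 7. Compound 8 is converted with Me3SiOTf and Et3N into its silyl ketene acetal, ethyl 3-ethoxy-2-methyl-3-(trimethylsilyloxy)prop-2-enoate F1. F1 is added to 7 in a Mukaiyama–Michael reaction promoted by LiClO4 in Et2O, where no free base is present, to give the silyl enol ether diethyl 2-[(5S,6R)-6-(methoxymethoxy)-5-methyl-2-(trimethylsilyloxy)hept-2-en-4-yl]-2-methylpropanedioate F2. Mild aqueous hydrolysis gives 9, now isolated, and the route is rejoined at 9, which is closed to 10 with NaOEt in EtOH in the absence of any enone.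

Step 7. The most likely failures are disproportionation (the hydrogen set free is transferred to further 12, with loss of a ring oxygen) and erosion of configuration at C4 by reversible dehydrogenation of the side chain on the hot metal surface. The fallback sets out from 12. Double O-silylation with Me3SiOTf and Et3N gives the bis-silyl dienol ether ({5-[(2S,3R)-3-(methoxymethoxy)butan-2-yl]-4-methylcyclohexa-1,3-diene-1,3-diyl}bis(oxy))bis(trimethylsilane) F3. DDQ at 0 °C dehydrogenates F3 across its two saturated ring carbons to the bis-silyl resorcinol ether ({5-[(2S,3R)-3-(methoxymethoxy)butan-2-yl]-4-methyl-1,3-phenylene}bis(oxy))bis(trimethylsilane) F4. K2CO3 in MeOH returns the route to 13.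

Step 8. The most likely failure is intermolecular alkoxymethylation at C7 and oligomer formation, because C7 lies between two free hydroxyls and the acetal can also ionise toward a free methoxymethyl cation. The fallback sets out from 13. Both phenols are silylated with t-BuMe2SiCl and imidazole to give ({5-[(2S,3R)-3-(methoxymethoxy)butan-2-yl]-4-methyl-1,3-phenylene}bis(oxy))bis(tert-butyldimethylsilane) F5, in which C7 is shielded between two bulky silyl ethers. Cyclisation with catalytic Me3SiOTf gives (3R,4S)-6,8-bis(tert-butyldimethylsilyloxy)-3,4,5-trimethyl-3,4-dihydro-1H-isochromene F6, and Bu4NF returns the route to 14.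

Step 9. The most likely failures are loss of site control (hydride abstraction from the C5 methyl, which is also ortho and para to hydroxyls) and conjugate addition of unreacted 14 through its C7 to C1 of newly formed 15. The fallback sets out from 13 and never has 14 and 15 in one flask. Vilsmeier–Haack formylation (POCl3, DMF) at C8a, para to the C6 hydroxyl, gives 2,4-dihydroxy-6-[(2S,3R)-3-(methoxymethoxy)butan-2-yl]-5-methylbenzaldehyde F7. Aqueous HCl in THF removes the acetal, the freed hydroxyl closes onto the aldehyde to the lactol (3R,4S)-3,4,5-trimethyl-3,4-dihydro-1H-isochromene-1,6,8-triol F8, and F8 loses water to rejoin the route at 15.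

Step 11. The most likely failures are self-condensation of 15 (its own C7 adding to C1 of a second molecule), dimerisation of 17 outrunning the cross-coupling, and acid-promoted cyclodehydration of the product to a xanthene. The fallback sets out from 14. Two molecules of 14 are bridged with formaldehyde (0.5 equiv) under mild acid to give bis[(3R,4S)-6,8-dihydroxy-3,4,5-trimethyl-3,4-dihydro-1H-isochromen-7-yl]methane F9, the same structure as A1. One equivalent of DDQ then oxidises one C1H2 group; the singly oxidised product would be separated from unchanged F9 (to be recycled) and doubly oxidised material, and the route is rejoined at 18.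

## Further compounds

F1 | step 5 | ethyl 3-ethoxy-2-methyl-3-(trimethylsilyloxy)prop-2-enoate | CCOC(=O)C(C)=C(OCC)O[Si](C)(C)C
F2 | step 5 | diethyl 2-[(5S,6R)-6-(methoxymethoxy)-5-methyl-2-(trimethylsilyloxy)hept-2-en-4-yl]-2-methylpropanedioate | CCOC(=O)C(C)(C(=O)OCC)C(C=C(C)O[Si](C)(C)C)[C@H](C)[C@@H](C)OCOC
F3 | step 7 | ({5-[(2S,3R)-3-(methoxymethoxy)butan-2-yl]-4-methylcyclohexa-1,3-diene-1,3-diyl}bis(oxy))bis(trimethylsilane) | CC1=C(O[Si](C)(C)C)C=C(O[Si](C)(C)C)CC1[C@H](C)[C@@H](C)OCOC
F4 | step 7 | ({5-[(2S,3R)-3-(methoxymethoxy)butan-2-yl]-4-methyl-1,3-phenylene}bis(oxy))bis(trimethylsilane) | Cc1c(O[Si](C)(C)C)cc(O[Si](C)(C)C)cc1[C@H](C)[C@@H](C)OCOC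
F5 | step 8 | ({5-[(2S,3R)-3-(methoxymethoxy)butan-2-yl]-4-methyl-1,3-phenylene}bis(oxy))bis(tert-butyldimethylsilane) | Cc1c(O[Si](C)(C)C(C)(C)C)cc(O[Si](C)(C)C(C)(C)C)cc1[C@H](C)[C@@H](C)OCOC
F6 | step 8 | (3R,4S)-6,8-bis(tert-butyldimethylsilyloxy)-3,4,5-trimethyl-3,4-dihydro-1H-isochromene | Cc1c(O[Si](C)(C)C(C)(C)C)cc(O[Si](C)(C)C(C)(C)C)c2c1[C@H](C)[C@@H](C)OC2
F7 | step 9 | 2,4-dihydroxy-6-[(2S,3R)-3-(methoxymethoxy)butan-2-yl]-5-methylbenzaldehyde | Cc1c(O)cc(O)c(C=O)c1[C@H](C)[C@@H](C)OCOC
F8 | step 9 | (3R,4S)-3,4,5-trimethyl-3,4-dihydro-1H-isochromene-1,6,8-triol (C1 epimers) | Cc1c(O)cc(O)c2c1[C@H](C)[C@@H](C)OC2O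
F9 | step 11 | bis[(3R,4S)-6,8-dihydroxy-3,4,5-trimethyl-3,4-dihydro-1H-isochromen-7-yl]methane | C(c1c(O)c(C)c2c(c1O)CO[C@H](C)[C@H]2C)c1c(O)c(C)c2c(c1O)CO[C@H](C)[C@H]2C
A1 | alternative 1 | bis[(3R,4S)-6,8-dihydroxy-3,4,5-trimethylisochroman-7-yl]methane | C(c1c(O)c(C)c2c(c1O)CO[C@H](C)[C@H]2C)c1c(O)c(C)c2c(c1O)CO[C@H](C)[C@H]2C
A2 | alternative 2 | bis{4-[(2S,3R)-3-hydroxybutan-2-yl]-2,6-dimethoxy-3-methylphenyl}methane | C(c1c(OC)c(C)c([C@H](C)[C@@H](C)O)cc1OC)c1c(OC)c(C)c([C@H](C)[C@@H](C)O)cc1OC
A3 | alternative 2 | bis{2,6-dimethoxy-3-methyl-4-[(2R,3R)-3-methyloxiran-2-yl]phenyl}methane | C(c1c(OC)c(C)c([C@H]2O[C@@H]2C)cc1OC)c1c(OC)c(C)c([C@H]2O[C@@H]2C)cc1OC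
A4 | alternative 2 | bis{2,6-dimethoxy-3-methyl-4-[(E)-prop-1-en-1-yl]phenyl}methane | C(c1c(OC)c(C)c(/C=C/C)cc1OC)c1c(OC)c(C)c(/C=C/C)cc1OC
A5 | alternative 3 | (3R,4S)-6,8-dimethoxy-3,4,5-trimethylisochroman | COc1cc(OC)c2c(c1C)[C@H](C)[C@@H](C)OC2
A6 | alternative 3 | (2R,3S)-3-(3,5-dimethoxy-2,6-dimethylphenyl)butan-2-ol | COc1cc(OC)c(C)c([C@H](C)[C@@H](C)O)c1C
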